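**Retrosynthetic overview**

1. Numbering: ring A carbons as in the starting coumarin (C4a, C5, C6, C7, C8, C8a); chain C1–C4 counted from the benzhydryl carbon; ring B on C1, ring D on C4. The plan rests on ring A, where the ketone-bearing C8 and the hydroxyl-bearing C8a are neighbours: C8 lies between C7–O and C8a, and C8a lies next to C4a, the carbon that carries C1.
2. Last disconnection: the four O-benzyl groups. Before it, the C8–C(=O) and C8a–O bonds are made together by inserting the ring A aryne (C8≡C8a) into the C–O bond of 3-(4-methoxyphenyl)propanoic acid.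
3. The aryne precursor (C8–SiMe3, C8a–OTf) comes from the single free ring A phenol (C8a–OH, the former lactone oxygen of a 4-aryl-dihydrocoumarin) by carbamate-directed ortho-silylation, carbamate removal and triflation.
4. Chain: C1 by rhodium-catalysed asymmetric conjugate arylation of 5,7-bis(benzyloxy)coumarin; C2 by trans-selective enolate methylation; C3 and C4 by Weinreb amide, benzyl ketone, (Z)-enol triflate, methyl Negishi coupling and iridium-catalysed asymmetric hydrogenation.
5. No ring is formed in the route: rings A, B, D and the anisyl ring come with the starting materials, and the lactone ring of the coumarin is opened in step 4.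

Key step: step 13

Assumption: the sense of induction of (R)-Segphos in step 2 is taken from the known 4-arylchroman-2-one series, and the hand of the iridium ligand in step 9 is to be fixed in a test run, both enantiomers being available.

**Route**

Step 1
Reactants: 1 5,7-dihydroxycoumarin
Product: 2 5,7-bis(benzyloxy)coumarin
Conditions: BnBr, K2CO3, DMF, 60 °C
Reagents that add atoms: benzyl bromide, BrCc1ccccc1
Why: Williamson etherification of both phenols; the lactone is stable to K2CO3 in DMF.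

Step 2
Reactants: 2 5,7-bis(benzyloxy)coumarin; 3 4-(benzyloxy)phenylboronic acid
Product: 4 (4R)-5,7-bis(benzyloxy)-4-[4-(benzyloxy)phenyl]chroman-2-one
Conditions: Rh(acac)(C2H4)2 (3 mol %), (R)-Segphos, excess 3, dioxane/H2O 10:1, 60 °C
Reagents that add atoms: none
Why: Hayashi–Miyaura asymmetric 1,4-addition: the aryl–rhodium species formed from 3 adds across C3=C4 of the coumarin and water protonates the enolate, the (R)-Segphos ligand selecting the enantioface so that C1 (coumarin C4) should form as (R).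

Step 3
Reactants: 4 (4R)-5,7-bis(benzyloxy)-4-[4-(benzyloxy)phenyl]chroman-2-one
Product: 6 (3S,4R)-5,7-bis(benzyloxy)-4-[4-(benzyloxy)phenyl]-3-methylchroman-2-one, via lithium enolate 5 (not isolated)
Conditions: LiN(SiMe3)2, THF, −78 °C; MeI, −78 → −40 °C
Reagents that add atoms: iodomethane, CI
Why: Alkylation of the lactone enolate; the C4 aryl group, held pseudoaxial by the peri C5 benzyloxy group, shields one face, so the methyl group should enter anti to it and set C2 trans to the C1 aryl group, and the low temperature keeps the aryl ester enolate from fragmenting.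

Step 4
Reactants: 6 (3S,4R)-5,7-bis(benzyloxy)-4-[4-(benzyloxy)phenyl]-3-methylchroman-2-one
Product: 7 (2S,3R)-3-[2,4-bis(benzyloxy)-6-hydroxyphenyl]-3-[4-(benzyloxy)phenyl]-N-methoxy-N,2-dimethylpropanamide
Conditions: MeNH(OMe)·HCl, AlMe3, CH2Cl2, 0 °C → rt; aqueous KNaC4H4O6 work-up
Reagents that add atoms: N,O-dimethylhydroxylamine hydrochloride, CNOC.Cl
Why: Weinreb amide formation by aminolysis of the aryl ester with the aluminium amide; it opens the lactone without touching C1 or C2 and leaves C8a–OH as the only free phenol of ring A.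

Step 5
Reactants: 7 (2S,3R)-3-[2,4-bis(benzyloxy)-6-hydroxyphenyl]-3-[4-(benzyloxy)phenyl]-N-methoxy-N,2-dimethylpropanamide
Product: 8 3,5-bis(benzyloxy)-2-{(1R,2S)-1-[4-(benzyloxy)phenyl]-3-[methoxy(methyl)amino]-2-methyl-3-oxopropyl}phenyl diethylcarbamate
Conditions: NaH, THF, 0 °C; ClC(O)NEt2, 0 °C → rt
Reagents that add atoms: N,N-diethylcarbamoyl chloride, CCN(CC)C(Cl)=O
Why: O-carbamoylation of the sodium phenoxide; the diethylcarbamate protects C8a–O through steps 6 to 9 and is the directing group of step 10.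

Step 6
Reactants: 8 the Weinreb amide carbamate; 9 4-(benzyloxy)benzyl chloride
Product: 11 3,5-bis(benzyloxy)-2-{(1R,2S)-1,4-bis[4-(benzyloxy)phenyl]-2-methyl-3-oxobutyl}phenyl diethylcarbamate, via 4-(benzyloxy)benzylmagnesium chloride 10 (not isolated)
Conditions: 9, Mg, THF, 0 °C; then 8, THF, −20 → 0 °C; aqueous NH4Cl
Reagents that add atoms: none
Why: Grignard addition to a Weinreb amide stops at the chelated tetrahedral intermediate, so the ketone appears only on work-up (no over-addition, no epimerisation of C2), and the aryl carbamate is far less electrophilic than the amide.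

Step 7
Reactants: 11 the benzyl ketone
Product: 13 (1Z,3S,4R)-4-[2,4-bis(benzyloxy)-6-(diethylcarbamoyloxy)phenyl]-1,4-bis[4-(benzyloxy)phenyl]-3-methylbut-1-en-2-yl trifluoromethanesulfonate, via potassium (Z)-enolate 12 (not isolated)
Conditions: KN(SiMe3)2, THF, −78 °C; PhNTf2, −78 → 0 °C
Reagents that add atoms: N-phenylbis(trifluoromethanesulfonimide), O=S(=O)(N(c1ccccc1)S(=O)(=O)C(F)(F)F)C(F)(F)F
Why: Kinetic deprotonation at the benzylic C4 (more acidic and less hindered than the tertiary C2–H, so C2 keeps its configuration) should give the enolate with ring D cis to oxygen, which avoids allylic strain with the branched C2 substituent, and PhNTf2 traps it on oxygen as the (Z)-enol triflate.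

Step 8
Reactants: 13 the (Z)-enol triflate
Product: 14 3,5-bis(benzyloxy)-2-{(1R,2S,3E)-1,4-bis[4-(benzyloxy)phenyl]-2,3-dimethylbut-3-en-1-yl}phenyl diethylcarbamate
Conditions: MeZnCl, Pd(PPh3)4 (5 mol %), THF, 50 °C
Reagents that add atoms: methylzinc chloride, C[Zn]Cl
Why: Negishi coupling of the alkenyl triflate at zerovalent palladium proceeds with retention of alkene geometry and should give the (E)-trisubstituted alkene; the aryl carbamate and the benzyl ethers do not undergo oxidative addition under these conditions.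

Step 9
Reactants: 14 the (E)-alkene
Product: 15 3,5-bis(benzyloxy)-2-{(1R,2R,3S)-1,4-bis[4-(benzyloxy)phenyl]-2,3-dimethylbutyl}phenyl diethylcarbamate
Conditions: H2 (50 bar), [Ir(cod)(tBu-PHOX)][B(C6H3(CF3)2)4] (2 mol %, whichever enantiomer leads to the 3S product), CH2Cl2, rt
Reagents that add atoms: none
Why: Iridium-catalysed asymmetric hydrogenation of an unfunctionalised trisubstituted aryl alkene with a chiral P,N ligand (Pfaltz type; cod = 1,5-cyclooctadiene, tBu-PHOX = 4-tert-butyl-2-[2-(diphenylphosphanyl)phenyl]-4,5-dihydrooxazole): H2 adds syn to the alkene face chosen by the ligand rather than by the C2 centre, which should set C3 as (3S), and the homogeneous catalyst does not cleave benzyl ethers.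

Step 10
Reactants: 15 the saturated carbamate
Product: 17 3,5-bis(benzyloxy)-2-{(1R,2R,3S)-1,4-bis[4-(benzyloxy)phenyl]-2,3-dimethylbutyl}-6-(trimethylsilyl)phenyl diethylcarbamate, via C8 aryllithium 16 (not isolated)
Conditions: sec-BuLi, TMEDA, THF, −78 °C; Me3SiCl, −78 °C → rt
Reagents that add atoms: chlorotrimethylsilane, C[Si](C)(C)Cl
Why: Directed ortho-metalation (Snieckus): the carbamate guides the base to C8–H, its only ortho ring hydrogen and one also acidified by the C7 benzyloxy group, while the shielded tertiary C1–H and the benzyl ether CH2 groups react more slowly at −78 °C and the anionic Fries shift needs higher temperature, so Me3SiCl should silylate C8.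

Step 11
Reactants: 17 the C8-silyl carbamate
Product: 18 3,5-bis(benzyloxy)-2-{(1R,2R,3S)-1,4-bis[4-(benzyloxy)phenyl]-2,3-dimethylbutyl}-6-(trimethylsilyl)phenol
Conditions: LiAlH4, THF, 0 → 50 °C; aqueous KNaC4H4O6 work-up (no acid)
Reagents that add atoms: none
Why: Reductive cleavage of the aryl carbamate: hydride adds to the carbamoyl C=O, the phenoxide is expelled and the formamide is reduced on to the amine; the aryl C–Si bond and the benzyl ethers are inert to hydride, and the acid-free work-up avoids protodesilylation of the electron-rich aryl silane.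

Step 12
Reactants: 18 the ortho-silyl phenol
Product: 19 3,5-bis(benzyloxy)-2-{(1R,2R,3S)-1,4-bis[4-(benzyloxy)phenyl]-2,3-dimethylbutyl}-6-(trimethylsilyl)phenyl trifluoromethanesulfonate
Conditions: KN(SiMe3)2, THF, −78 °C; PhNTf2, −78 °C → rt
Reagents that add atoms: N-phenylbis(trifluoromethanesulfonimide), O=S(=O)(N(c1ccccc1)S(=O)(=O)C(F)(F)F)C(F)(F)F
Why: O-sulfonylation of the potassium phenoxide under basic, acid-free conditions gives the ortho-silylaryl triflate, the standard fluoride-triggered aryne precursor.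

Step 13
Reactants: 19 the ortho-silylaryl triflate; 20 3-(4-methoxyphenyl)propanoic acid
Product: 22 1-{4,6-bis(benzyloxy)-3-[(1R,2R,3S)-1,4-bis[4-(benzyloxy)phenyl]-2,3-dimethylbutyl]-2-hydroxyphenyl}-3-(4-methoxyphenyl)propan-1-one, via ring A aryne 21 (not isolated)
Conditions: 20 (3 equiv), CsF (6 equiv), THF, 125 °C, sealed tube; 19 added last
Reagents that add atoms: none
Why: Fluoride attacks the C8 silicon of 19 and triflate leaves from C8a, giving aryne 21 (C8≡C8a); the cesium carboxylate of 20 adds through oxygen to C8a, the resulting C8 aryl anion attacks the ester carbonyl held on the neighbouring oxygen, and the four-membered alkoxide opens to the ortho-acyl phenoxide, so the C8a–O and C8–C(=O) bonds form on adjacent carbons in one operation. The closest known reaction type is the insertion of arynes from ortho-silylaryl triflates into the C–O bond of carboxylic acids (CsF, THF, about 125 °C), which gives ortho-hydroxyaryl ketones. No ring is closed and no stereocentre is formed; C1 to C3 are not touched by these basic conditions, which contain no Lewis acid. The step needs regioselective addition to the unsymmetrical aryne: the C7 benzyloxy group, through its inductive pull and the distortion it imposes on the aryne, should send the oxygen nucleophile to the distal carbon C8a so that the negative charge develops at C8 next to oxygen, and this electronic bias has to override the steric shielding of C8a by the C1 substituent on C4a. It also needs acyl transfer to outrun protonation of the aryl anion, which the high temperature, the aprotic medium and the excess CsF (20 present as carboxylate before 19 is added) should favour.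

Step 14
Reactants: 22 the tetrabenzyl ether
Product: 23 1-{3-[(1R,2R,3S)-1,4-bis(4-hydroxyphenyl)-2,3-dimethylbutyl]-2,4,6-trihydroxyphenyl}-3-(4-methoxyphenyl)propan-1-one
Conditions: H2 (1 atm), Pd/C (10 %), EtOAc/MeOH, rt
Reagents that add atoms: none
Why: Hydrogenolysis of the four benzyl ethers over palladium; the methyl ether, the hydrogen-bonded 2,4,6-trioxygenated aryl ketone and the three stereocentres should be untouched.

**Compound list**

1 | 5,7-dihydroxycoumarin | O=C1C=Cc2c(O)cc(O)cc2O1 | starting material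
2 | 5,7-bis(benzyloxy)coumarin | O=C1C=Cc2c(OCc3ccccc3)cc(OCc3ccccc3)cc2O1 | intermediate
3 | 4-(benzyloxy)phenylboronic acid | OB(O)c1ccc(OCc2ccccc2)cc1 | starting material
4 | (4R)-5,7-bis(benzyloxy)-4-[4-(benzyloxy)phenyl]chroman-2-one | O1c2cc(OCc3ccccc3)cc(OCc3ccccc3)c2[C@@H](c2ccc(OCc3ccccc3)cc2)CC1=O | intermediate
5 | lithium enolate of 4 | O1c2cc(OCc3ccccc3)cc(OCc3ccccc3)c2[C@@H](c2ccc(OCc3ccccc3)cc2)C=C1[O-].[Li+] | intermediate
6 | (3S,4R)-5,7-bis(benzyloxy)-4-[4-(benzyloxy)phenyl]-3-methylchroman-2-one (trans) | O1c2cc(OCc3ccccc3)cc(OCc3ccccc3)c2[C@@H](c2ccc(OCc3ccccc3)cc2)[C@H](C)C1=O | intermediate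
7 | (2S,3R)-3-[2,4-bis(benzyloxy)-6-hydroxyphenyl]-3-[4-(benzyloxy)phenyl]-N-methoxy-N,2-dimethylpropanamide | Oc1cc(OCc2ccccc2)cc(OCc2ccccc2)c1[C@@H](c3ccc(OCc2ccccc2)cc3)[C@H](C)C(=O)N(C)OC | intermediate
8 | 3,5-bis(benzyloxy)-2-{(1R,2S)-1-[4-(benzyloxy)phenyl]-3-[methoxy(methyl)amino]-2-methyl-3-oxopropyl}phenyl diethylcarbamate | CCN(CC)C(=O)Oc1cc(OCc2ccccc2)cc(OCc2ccccc2)c1[C@@H](c3ccc(OCc2ccccc2)cc3)[C@H](C)C(=O)N(C)OC | intermediate
9 | 4-(benzyloxy)benzyl chloride | ClCc1ccc(OCc2ccccc2)cc1 | starting material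
10 | 4-(benzyloxy)benzylmagnesium chloride | Cl[Mg]Cc1ccc(OCc2ccccc2)cc1 | intermediate
11 | 3,5-bis(benzyloxy)-2-{(1R,2S)-1,4-bis[4-(benzyloxy)phenyl]-2-methyl-3-oxobutyl}phenyl diethylcarbamate | CCN(CC)C(=O)Oc1cc(OCc2ccccc2)cc(OCc2ccccc2)c1[C@@H](c3ccc(OCc2ccccc2)cc3)[C@H](C)C(=O)Cc4ccc(OCc2ccccc2)cc4 | intermediate
12 | potassium (Z)-enolate of 11 | CCN(CC)C(=O)Oc1cc(OCc2ccccc2)cc(OCc2ccccc2)c1[C@@H](c3ccc(OCc2ccccc2)cc3)[C@H](C)/C([O-])=C/c4ccc(OCc2ccccc2)cc4.[K+] | intermediate
13 | (1Z,3S,4R)-4-[2,4-bis(benzyloxy)-6-(diethylcarbamoyloxy)phenyl]-1,4-bis[4-(benzyloxy)phenyl]-3-methylbut-1-en-2-yl trifluoromethanesulfonate | CCN(CC)C(=O)Oc1cc(OCc2ccccc2)cc(OCc2ccccc2)c1[C@@H](c3ccc(OCc2ccccc2)cc3)[C@H](C)/C(OS(=O)(=O)C(F)(F)F)=C/c4ccc(OCc2ccccc2)cc4 | intermediate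
14 | 3,5-bis(benzyloxy)-2-{(1R,2S,3E)-1,4-bis[4-(benzyloxy)phenyl]-2,3-dimethylbut-3-en-1-yl}phenyl diethylcarbamate | CCN(CC)C(=O)Oc1cc(OCc2ccccc2)cc(OCc2ccccc2)c1[C@@H](c3ccc(OCc2ccccc2)cc3)[C@H](C)/C(C)=C/c4ccc(OCc2ccccc2)cc4 | intermediate
15 | 3,5-bis(benzyloxy)-2-{(1R,2R,3S)-1,4-bis[4-(benzyloxy)phenyl]-2,3-dimethylbutyl}phenyl diethylcarbamate | CCN(CC)C(=O)Oc1cc(OCc2ccccc2)cc(OCc2ccccc2)c1[C@@H](c3ccc(OCc2ccccc2)cc3)[C@H](C)[C@@H](C)Cc4ccc(OCc2ccccc2)cc4 | intermediate
16 | C8 aryllithium of 15 | CCN(CC)C(=O)Oc1c([Li])c(OCc2ccccc2)cc(OCc2ccccc2)c1[C@@H](c3ccc(OCc2ccccc2)cc3)[C@H](C)[C@@H](C)Cc4ccc(OCc2ccccc2)cc4 | intermediate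
17 | 3,5-bis(benzyloxy)-2-{(1R,2R,3S)-1,4-bis[4-(benzyloxy)phenyl]-2,3-dimethylbutyl}-6-(trimethylsilyl)phenyl diethylcarbamate | CCN(CC)C(=O)Oc1c([Si](C)(C)C)c(OCc2ccccc2)cc(OCc2ccccc2)c1[C@@H](c3ccc(OCc2ccccc2)cc3)[C@H](C)[C@@H](C)Cc4ccc(OCc2ccccc2)cc4 | intermediate
18 | 3,5-bis(benzyloxy)-2-{(1R,2R,3S)-1,4-bis[4-(benzyloxy)phenyl]-2,3-dimethylbutyl}-6-(trimethylsilyl)phenol | Oc1c([Si](C)(C)C)c(OCc2ccccc2)cc(OCc2ccccc2)c1[C@@H](c3ccc(OCc2ccccc2)cc3)[C@H](C)[C@@H](C)Cc4ccc(OCc2ccccc2)cc4 | intermediate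
19 | 3,5-bis(benzyloxy)-2-{(1R,2R,3S)-1,4-bis[4-(benzyloxy)phenyl]-2,3-dimethylbutyl}-6-(trimethylsilyl)phenyl trifluoromethanesulfonate | FC(F)(F)S(=O)(=O)Oc1c([Si](C)(C)C)c(OCc2ccccc2)cc(OCc2ccccc2)c1[C@@H](c3ccc(OCc2ccccc2)cc3)[C@H](C)[C@@H](C)Cc4ccc(OCc2ccccc2)cc4 | intermediate
20 | 3-(4-methoxyphenyl)propanoic acid | COc1ccc(CCC(=O)O)cc1 | starting material
21 | ring A aryne (C8≡C8a): 4,6-bis(benzyloxy)-3-{(1R,2R,3S)-1,4-bis[4-(benzyloxy)phenyl]-2,3-dimethylbutyl}benzyne | C1#CC(OCc2ccccc2)=CC(OCc2ccccc2)=C1[C@@H](c3ccc(OCc2ccccc2)cc3)[C@H](C)[C@@H](C)Cc4ccc(OCc2ccccc2)cc4 | intermediate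
22 | 1-{4,6-bis(benzyloxy)-3-[(1R,2R,3S)-1,4-bis[4-(benzyloxy)phenyl]-2,3-dimethylbutyl]-2-hydroxyphenyl}-3-(4-methoxyphenyl)propan-1-one | COc1ccc(CCC(=O)c2c(OCc3ccccc3)cc(OCc3ccccc3)c([C@@H](c4ccc(OCc3ccccc3)cc4)[C@H](C)[C@@H](C)Cc5ccc(OCc3ccccc3)cc5)c2O)cc1 | intermediate
23 | 1-{3-[(1R,2R,3S)-1,4-bis(4-hydroxyphenyl)-2,3-dimethylbutyl]-2,4,6-trihydroxyphenyl}-3-(4-methoxyphenyl)propan-1-one (CNP0193401.1) | COc1ccc(CCC(=O)c2c(O)cc(O)c([C@@H](c3ccc(O)cc3)[C@H](C)[C@@H](C)Cc3ccc(O)cc3)c2O)cc1 | target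

**Step count**

Total steps: 14. Longest linear sequence: 14 steps (1 → 23).

**Steps most likely to fail**

Step 13 (key step). What may go wrong:
- the carboxylate adds to C8 instead of C8a under the steric influence of the C1 substituent;
- the aryl anion is protonated before acyl transfer, giving an O-aryl ester instead of the ketone;
- 19 is protodesilylated before the aryne forms.

The fallback uses no aryne, sets out from 15 and comes back at 23. LiAlH4 in THF removes the carbamate from 15 to give the tetrabenzyl phenol F1. Hydrogenolysis (H2, Pd/C) gives the pentaphenol F2. Friedel–Crafts C-acylation of F2 with acid 20 in BF3·OEt2 (60–70 °C) should then give 23 directly. In F2 the two free ring A positions C6 and C8 are constitutionally equivalent, so the acylation has no regiochemical problem, and the phloroglucinol ring A is far more nucleophilic than rings B and D. The price is that the benzhydryl C1–C4a bond meets a Lewis acid, which the main route avoids.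

Step 9. What may go wrong: poor facial selectivity if the C2 centre opposes the catalyst, or low conversion of the hindered trisubstituted alkene.

The fallback sets out from 8 and comes back at 15, and sets C3 by conjugate reduction instead of alkene hydrogenation. MeMgBr converts Weinreb amide 8 into the methyl ketone F3. Horner–Wadsworth–Emmons olefination with triethyl phosphonoacetate and NaH gives the (E)-enoate F4. Copper hydride conjugate reduction (Cu(OAc)2, DTBM-Segphos of the hand that gives 3S, polymethylhydrosiloxane, t-BuOH) sets C3 in the saturated ester F5; ligand control is strong for β,β-disubstituted enoates. LiOH gives the acid F6, and N-hydroxyphthalimide with diisopropylcarbodiimide gives the redox-active ester F7. Nickel-catalysed decarboxylative arylation of F7 with boronic acid 3 (NiCl2·6H2O, bathophenanthroline, Et3N, dioxane/DMF) forms the C4–ring D bond and returns 15.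

Step 2. What may go wrong: slow carbometalation at coumarin C4 because of the peri C5 benzyloxy group, so that protodeboronation of 3 wins.

The fallback sets out from 2 (with 3) and comes back at 4, and sets C1 by hydride delivery instead of aryl delivery. Oxidative Heck arylation of 2 with 3 (Pd(OAc)2, 1,10-phenanthroline, O2, DMF) gives the 4-arylcoumarin F8. Copper hydride asymmetric conjugate reduction of F8 (Cu(OAc)2, DTBM-Segphos of the hand that gives 4R, diethoxymethylsilane, t-BuOH) should give 4. If the lactone carbonyl is reduced as well, the product is the lactol F9, which Ag2CO3 on Celite oxidises back to 4.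

Further compounds

F1 | step 13 | 3,5-bis(benzyloxy)-2-{(1R,2R,3S)-1,4-bis[4-(benzyloxy)phenyl]-2,3-dimethylbutyl}phenol | Oc1cc(OCc2ccccc2)cc(OCc2ccccc2)c1[C@@H](c3ccc(OCc2ccccc2)cc3)[C@H](C)[C@@H](C)Cc4ccc(OCc2ccccc2)cc4
F2 | step 13 | 2-[(1R,2R,3S)-1,4-bis(4-hydroxyphenyl)-2,3-dimethylbutyl]benzene-1,3,5-triol | Oc1cc(O)cc(O)c1[C@@H](c3ccc(O)cc3)[C@H](C)[C@@H](C)Cc4ccc(O)cc4
F3 | step 9 | 3,5-bis(benzyloxy)-2-{(1R,2S)-1-[4-(benzyloxy)phenyl]-2-methyl-3-oxobutyl}phenyl diethylcarbamate | CCN(CC)C(=O)Oc1cc(OCc2ccccc2)cc(OCc2ccccc2)c1[C@@H](c3ccc(OCc2ccccc2)cc3)[C@H](C)C(C)=O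
F4 | step 9 | ethyl (2E,4S,5R)-5-[2,4-bis(benzyloxy)-6-(diethylcarbamoyloxy)phenyl]-5-[4-(benzyloxy)phenyl]-3,4-dimethylpent-2-enoate | CCN(CC)C(=O)Oc1cc(OCc2ccccc2)cc(OCc2ccccc2)c1[C@@H](c3ccc(OCc2ccccc2)cc3)[C@H](C)/C(C)=C/C(=O)OCC
F5 | step 9 | ethyl (3S,4R,5R)-5-[2,4-bis(benzyloxy)-6-(diethylcarbamoyloxy)phenyl]-5-[4-(benzyloxy)phenyl]-3,4-dimethylpentanoate | CCN(CC)C(=O)Oc1cc(OCc2ccccc2)cc(OCc2ccccc2)c1[C@@H](c3ccc(OCc2ccccc2)cc3)[C@H](C)[C@@H](C)CC(=O)OCC
F6 | step 9 | (3S,4R,5R)-5-[2,4-bis(benzyloxy)-6-(diethylcarbamoyloxy)phenyl]-5-[4-(benzyloxy)phenyl]-3,4-dimethylpentanoic acid | CCN(CC)C(=O)Oc1cc(OCc2ccccc2)cc(OCc2ccccc2)c1[C@@H](c3ccc(OCc2ccccc2)cc3)[C@H](C)[C@@H](C)CC(=O)O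
F7 | step 9 | 1,3-dioxoisoindolin-2-yl (3S,4R,5R)-5-[2,4-bis(benzyloxy)-6-(diethylcarbamoyloxy)phenyl]-5-[4-(benzyloxy)phenyl]-3,4-dimethylpentanoate | CCN(CC)C(=O)Oc1cc(OCc2ccccc2)cc(OCc2ccccc2)c1[C@@H](c3ccc(OCc2ccccc2)cc3)[C@H](C)[C@@H](C)CC(=O)ON4C(=O)c5ccccc5C4=O
F8 | step 2 | 5,7-bis(benzyloxy)-4-[4-(benzyloxy)phenyl]coumarin | O=C1C=C(c2ccc(OCc3ccccc3)cc2)c2c(OCc3ccccc3)cc(OCc3ccccc3)cc2O1
F9 | step 2 | (4R)-5,7-bis(benzyloxy)-4-[4-(benzyloxy)phenyl]chroman-2-ol | O1c2cc(OCc3ccccc3)cc(OCc3ccccc3)c2[C@@H](c2ccc(OCc3ccccc3)cc2)CC1O
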